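**Retrosynthetic overview**

- The route rests on the central ring, numbered C1(OH), C2(H), C3(OH), C4(4-hydroxybenzyl), C5(2-phenylethyl), C6(4-hydroxybenzyl). This pentasubstituted resorcinol is the dehydro form of a cyclohexane-1,3-dione, whose three sp3 carbons C4–C6 can take their substituents from open-chain partners.
- Target 13 ⇒ resorcinol bis(anisyl) ether 12 (O-demethylation) ⇒ cyclohexane-1,3-dione 11 (dehydrogenation) ⇒ dione ester 9 (ester hydrolysis and decarboxylation).
- 9 ⇒ enone 5 + benzylmalonate 7 by Michael–Claisen annulation: C4–C5 by conjugate addition, C2–C3 by Claisen closure. This is the only ring formed in the route; the three outer benzene rings are bought.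
- 5 ⇒ ketophosphonate 3 (from 1 + 2) + aldehyde 4 by Horner–Wadsworth–Emmons olefination; 7 ⇒ diethyl malonate 6 + 2.

Key step: step 4

Remark: diones 9, 10 and 11 are written as diketo tautomers although they should exist largely as enols. They are carried as diastereomer mixtures, because step 6 removes every ring stereocentre and the target has none.

**Step 1**
Reactants: 1 dimethyl (2-oxopropyl)phosphonate; 2 4-methoxybenzyl chloride
Product: 3 dimethyl [1-(4-methoxyphenyl)-3-oxobutan-2-yl]phosphonate (racemic)
Conditions: 1 (1.2 equiv), NaH (1.1 equiv), THF, 0 °C; then 2 (1.0 equiv), NaI (0.1 equiv), rt to 50 °C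
Reagents that add atoms: none
Why: SN2 C-alkylation of the sodium enolate of a β-ketophosphonate by a reactive benzylic halide is standard, the slight excess of phosphonate keeps dialkylation minor, and the new stereocentre forms racemic and is lost in step 2.

**Step 2**
Reactants: 3 dimethyl [1-(4-methoxyphenyl)-3-oxobutan-2-yl]phosphonate; 4 3-phenylpropanal
Product: 5 (E)-3-(4-methoxybenzyl)-6-phenylhex-3-en-2-one
Conditions: Ba(OH)2·8H2O (0.8 equiv), THF, rt; then 4, THF/H2O (40:1), rt
Reagents that add atoms: none
Why: Horner–Wadsworth–Emmons olefination of an α-substituted β-ketophosphonate with an unhindered aliphatic aldehyde under mild Ba(OH)2 conditions tolerates the enolisable aldehyde and should favour the E-alkene (acetyl trans to the alkyl chain) on steric grounds; the alkene geometry is in any case erased in step 4.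

**Step 3**
Reactants: 6 diethyl malonate; 2 4-methoxybenzyl chloride
Product: 7 diethyl 2-(4-methoxybenzyl)malonate
Conditions: 6 (2.0 equiv), NaH (1.05 equiv), THF, 0 °C; then 2 (1.0 equiv), NaI (0.1 equiv), reflux
Reagents that add atoms: none
Why: Malonic ester alkylation (SN2) with a benzylic chloride is reliable, the excess of malonate suppresses dialkylation, and the aprotic medium avoids solvolysis of the ionisation-prone 4-methoxybenzyl chloride.

**Step 4**
Reactants: 5 (E)-3-(4-methoxybenzyl)-6-phenylhex-3-en-2-one; 7 diethyl 2-(4-methoxybenzyl)malonate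
Product: 9 ethyl 1,3-bis(4-methoxybenzyl)-4,6-dioxo-2-(2-phenylethyl)cyclohexane-1-carboxylate (diastereomer mixture), via open-chain Michael adduct 8 (not isolated)
Conditions: 7 (1.2 equiv), NaOEt (1.2 equiv), EtOH, rt; then 5 (1.0 equiv), reflux; 1 M HCl work-up
Reagents that add atoms: none
Why: Ethoxide turns 7 into its tertiary carbanion, which adds reversibly to the β-carbon of enone 5 (the C4–C5 bond of the later arene) to give 8 as its ketone enolate; proton transfer to the methyl enolate is followed by Claisen attack of that carbon on one malonate ester (the C2–C3 bond) with loss of ethoxide. The closest known reaction is the Michael–Claisen annulation of malonates with alk-3-en-2-ones to 4-alkoxycarbonylcyclohexane-1,3-diones, the classical entry to 5-alkylresorcinols, here with both partners carrying one more substituent. The single ring closes in 6-exo-trig mode at the ester carbonyl. The three ring stereocentres (the quaternary ester carbon and its two CH neighbours) form without control, under nothing more than the thermodynamic preference of the reversible steps, and none is needed because all three carbons become sp2 by step 6. The step needs 1,4- over 1,2-addition and closure through the methyl carbon, not through the benzyl-bearing α-carbon (which could only give a four-membered ring and an ester shift that yields no stabilised enolate here); both are secured because only the desired path ends in the 1,3-dione enolate, formed irreversibly with the full equivalent of base. The price is a slow conjugate addition between a tertiary carbanion and a trisubstituted enone, hence the prolonged reflux.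

**Step 5**
Reactants: 9 ethyl 1,3-bis(4-methoxybenzyl)-4,6-dioxo-2-(2-phenylethyl)cyclohexane-1-carboxylate
Product: 11 4,6-bis(4-methoxybenzyl)-5-(2-phenylethyl)cyclohexane-1,3-dione (diastereomer mixture), via β-keto acid 10 (not isolated)
Conditions: KOH (10 equiv), EtOH/H2O (1:1), reflux; then 6 M HCl to pH 1, 80 °C
Reagents that add atoms: none
Why: Saponification of the remaining ester (the ring carbonyls are shielded from retro-Claisen attack as the dione enolate) followed by acidification gives β-keto acid 10, which decarboxylates through the usual cyclic transition state on warming, turning the quaternary carbon into a CH.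

**Step 6**
Reactants: 11 4,6-bis(4-methoxybenzyl)-5-(2-phenylethyl)cyclohexane-1,3-dione
Product: 12 4,6-bis(4-methoxybenzyl)-5-(2-phenylethyl)benzene-1,3-diol
Conditions: Pd/C (10 wt% Pd), p-cymene, reflux, N2 sweep
Reagents that add atoms: none
Why: Catalytic dehydrogenation of cyclohexane-1,3-diones over Pd/C in a high-boiling arene is the classical route to resorcinols: loss of one H2 across C4–C5 (or into the exocyclic benzylic position) gives a tautomer of the arene that enolises irreversibly, which removes all ring stereocentres, and the nitrogen sweep carries H2 away so that carbonyl reduction is suppressed.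

**Step 7**
Reactants: 12 4,6-bis(4-methoxybenzyl)-5-(2-phenylethyl)benzene-1,3-diol
Product: 13 4,6-bis(4-hydroxybenzyl)-5-(2-phenylethyl)benzene-1,3-diol (target)
Conditions: BBr3 (6 equiv), CH2Cl2, −78 °C to 0 °C; then H2O, 0 °C
Reagents that add atoms: none
Why: BBr3 demethylation of aryl methyl ethers (Lewis acid complexation, then SN2 attack of bromide at methyl) is reliable; the free resorcinol hydroxyls only consume reagent as aryl borates that hydrolyse on work-up, and the low temperature guards the electron-rich diarylmethane links against acid-induced benzyl migration.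

**Compound list**

1 | dimethyl (2-oxopropyl)phosphonate | COP(=O)(CC(C)=O)OC | starting material
2 | 4-methoxybenzyl chloride | COc1ccc(CCl)cc1 | starting material
3 | dimethyl [1-(4-methoxyphenyl)-3-oxobutan-2-yl]phosphonate (racemic) | COP(=O)(OC)C(Cc1ccc(OC)cc1)C(C)=O | intermediate
4 | 3-phenylpropanal | O=CCCc1ccccc1 | starting material
5 | (E)-3-(4-methoxybenzyl)-6-phenylhex-3-en-2-one | CC(=O)/C(Cc1ccc(OC)cc1)=C/CCc1ccccc1 | intermediate
6 | diethyl malonate | CCOC(=O)CC(=O)OCC | starting material
7 | diethyl 2-(4-methoxybenzyl)malonate | CCOC(=O)C(Cc1ccc(OC)cc1)C(=O)OCC | intermediate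
8 | diethyl 2-(4-methoxybenzyl)-2-[2-(4-methoxybenzyl)-3-oxo-1-(2-phenylethyl)butyl]malonate (open-chain Michael adduct, diastereomer mixture, not isolated) | CCOC(=O)C(Cc1ccc(OC)cc1)(C(=O)OCC)C(CCc1ccccc1)C(Cc1ccc(OC)cc1)C(C)=O | intermediate
9 | ethyl 1,3-bis(4-methoxybenzyl)-4,6-dioxo-2-(2-phenylethyl)cyclohexane-1-carboxylate (diastereomer mixture) | CCOC(=O)C1(Cc2ccc(OC)cc2)C(=O)CC(=O)C(Cc2ccc(OC)cc2)C1CCc1ccccc1 | intermediate
10 | 1,3-bis(4-methoxybenzyl)-4,6-dioxo-2-(2-phenylethyl)cyclohexane-1-carboxylic acid (β-keto acid, diastereomer mixture, not isolated) | OC(=O)C1(Cc2ccc(OC)cc2)C(=O)CC(=O)C(Cc2ccc(OC)cc2)C1CCc1ccccc1 | intermediate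
11 | 4,6-bis(4-methoxybenzyl)-5-(2-phenylethyl)cyclohexane-1,3-dione (diastereomer mixture) | O=C1CC(=O)C(Cc2ccc(OC)cc2)C(CCc2ccccc2)C1Cc1ccc(OC)cc1 | intermediate
12 | 4,6-bis(4-methoxybenzyl)-5-(2-phenylethyl)benzene-1,3-diol | Oc1cc(O)c(Cc2ccc(OC)cc2)c(CCc2ccccc2)c1Cc1ccc(OC)cc1 | intermediate
13 | 4,6-bis(4-hydroxybenzyl)-5-(2-phenylethyl)benzene-1,3-diol (achiral) | Oc1ccc(Cc2c(O)cc(O)c(Cc3ccc(O)cc3)c2CCc2ccccc2)cc1 | target

**Step count**

Total step count: 7.
Longest linear sequence: 6 steps (steps 1, 2, 4, 5, 6, 7); step 3 is the one-step convergent branch.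

**Steps most likely to fail**

Step 4. The conjugate addition joins a tertiary carbanion to a trisubstituted enone and is slow and reversible. Retro-Michael reversion, parking of the enone as its extended dienolate and self-condensation of the enone may therefore outrun ring closure. The fallback sets out from 5 and 6 and comes back at 9; it moves the hindered C–C bond out of the annulation. Enone 5 is annulated with unsubstituted diethyl malonate 6 (NaOEt, EtOH, reflux), whose secondary carbanion adds readily. The open-chain adduct diethyl 2-[2-(4-methoxybenzyl)-3-oxo-1-(2-phenylethyl)butyl]malonate F1 closes in the flask to ethyl 3-(4-methoxybenzyl)-4,6-dioxo-2-(2-phenylethyl)cyclohexane-1-carboxylate F2. F2 is then converted into its dianion (LDA, 2.2 equiv, THF/DMPU, −78 to 0 °C). The second, more basic carbanion sits on the ester-bearing carbon, and alkylation there with 4-methoxybenzyl chloride 2 (dianion alkylation of a β-dicarbonyl system at the site deprotonated last) should give 9.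

Step 6. Dehydrogenation at three contiguous, fully substituted ring carbons may stall. Hydrogen held on the catalyst may also reduce a ring carbonyl, which after dehydration leads to loss of one ring oxygen. The fallback sets out from 11 and comes back at 13; it replaces catalytic dehydrogenation by halogenation–elimination. Iodine (2 equiv) in refluxing methanol first etherifies the dione in the flask to 3-methoxy-4,6-bis(4-methoxybenzyl)-5-(2-phenylethyl)cyclohex-2-en-1-one F3. F3 is iodinated next to the carbonyl and loses hydrogen iodide to aromatise. This should give 5-methoxy-2,4-bis(4-methoxybenzyl)-3-(2-phenylethyl)phenol F4, accompanied by some 1,5-dimethoxy-2,4-bis(4-methoxybenzyl)-3-(2-phenylethyl)benzene F5. The additional O-methyl groups do no harm: the mixture is treated with excess BBr3 under the conditions of step 7 and converges on 13.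

Step 5. Hydroxide attack on a quaternary ester that sits inside an anionic dione enolate may be very slow, and forcing conditions invite ring cleavage by retro-Claisen attack. The fallback sets out from 5 and comes back at 11; it unmasks the acid by hydrogenolysis instead of hydrolysis. Commercial dibenzyl malonate is alkylated with 2 (NaH, THF) to dibenzyl 2-(4-methoxybenzyl)malonate F6. F6 is annulated with 5 (NaH, THF, reflux) through the open-chain adduct dibenzyl 2-(4-methoxybenzyl)-2-[2-(4-methoxybenzyl)-3-oxo-1-(2-phenylethyl)butyl]malonate F7 to benzyl 1,3-bis(4-methoxybenzyl)-4,6-dioxo-2-(2-phenylethyl)cyclohexane-1-carboxylate F8. Hydrogenolysis of F8 (H2, Pd/C, EtOAc, rt) should free β-keto acid 10 under neutral conditions, and gentle warming decarboxylates it to 11.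

**Further compounds**

F1 | step 4 | diethyl 2-[2-(4-methoxybenzyl)-3-oxo-1-(2-phenylethyl)butyl]malonate | CCOC(=O)C(C(=O)OCC)C(CCc1ccccc1)C(Cc1ccc(OC)cc1)C(C)=O
F2 | step 4 | ethyl 3-(4-methoxybenzyl)-4,6-dioxo-2-(2-phenylethyl)cyclohexane-1-carboxylate | CCOC(=O)C1C(=O)CC(=O)C(Cc2ccc(OC)cc2)C1CCc1ccccc1
F3 | step 6 | 3-methoxy-4,6-bis(4-methoxybenzyl)-5-(2-phenylethyl)cyclohex-2-en-1-one | COC1=CC(=O)C(Cc2ccc(OC)cc2)C(CCc2ccccc2)C1Cc1ccc(OC)cc1
F4 | step 6 | 5-methoxy-2,4-bis(4-methoxybenzyl)-3-(2-phenylethyl)phenol | COc1cc(O)c(Cc2ccc(OC)cc2)c(CCc2ccccc2)c1Cc1ccc(OC)cc1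
F5 | step 6 | 1,5-dimethoxy-2,4-bis(4-methoxybenzyl)-3-(2-phenylethyl)benzene | COc1cc(OC)c(Cc2ccc(OC)cc2)c(CCc2ccccc2)c1Cc1ccc(OC)cc1
F6 | step 5 | dibenzyl 2-(4-methoxybenzyl)malonate | COc1ccc(CC(C(=O)OCc2ccccc2)C(=O)OCc2ccccc2)cc1
F7 | step 5 | dibenzyl 2-(4-methoxybenzyl)-2-[2-(4-methoxybenzyl)-3-oxo-1-(2-phenylethyl)butyl]malonate | O=C(OCc1ccccc1)C(Cc1ccc(OC)cc1)(C(=O)OCc1ccccc1)C(CCc1ccccc1)C(Cc1ccc(OC)cc1)C(C)=O
F8 | step 5 | benzyl 1,3-bis(4-methoxybenzyl)-4,6-dioxo-2-(2-phenylethyl)cyclohexane-1-carboxylate | O=C(OCc1ccccc1)C1(Cc2ccc(OC)cc2)C(=O)CC(=O)C(Cc2ccc(OC)cc2)C1CCc1ccccc1
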